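**The product.** X is made from Z and dissolved Q over the catalyst J, and once made it is slowly consumed by the same Q. Meanwhile Z also pairs with itself, which is a loss to X.

Z 0.70 M; G 200 mM (held); J 3.5 mM; time 2.0 d

    Z + Q + J → J + X (k1 = 2980 M⁻² h⁻¹)
    E ⇌ X, rate k2*(cs2 - [X]) while solid is left; crystals form when [X] > cs2 (cs2 = 0.32 M, k2 = 2.41 h⁻¹)
    2 Z → Z2 (k3 = 1.10 M⁻¹ h⁻¹)
    Q + X → Q.X (k4 = 0.0321 M⁻¹ h⁻¹)
    G ⇌ Q, rate k5*(csat - [Q]) (k5 = 0.583 h⁻¹, csat = 200 mM)

- percent here means Z units held: one Z2 counts as two
- what is said of X includes E
- for a step with 2 of a species take k times the square, and two of it per event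
- E is a solid; its amount is given per volume of the solution
- at the start none of Q is dissolved
- run time (flask): 2.0 d

- the X and E together standing at 2.0 d, as a percentage of the Z charged
- concentration of Q in solution at 2.0 d, in percent of saturation

**First instants.** Q starts from nothing and enters at most at 0.117 M h⁻¹, while Z pairs off at 1.08 M h⁻¹, which is faster. With Z and J as charged, dissolved Q has a half-life of 0.095 h by the step that makes X, less than the 1.19 h that transfer needs to half-fill the solution. So at the start we take gas transfer as the rate-limiting step for X.

**The middle.** We solve the two ends and join them where pairing has slowed to the supply, at Z = 0.230 M. Above this we count Z as lost to pairing, and below it as turned into X. This is crude, but it puts the peak of X near 32.9% of the charge. That peak is below the solubility 0.32 M, so we expect no crystals. Pairing takes 1.33 h to reach that point, and the supply needs 1.97 h more for the remainder.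

**The end.** Q then refills in a time short against 2.0 d, so the loss of X to Q.X becomes pseudo-first-order. We carry the fading half-life of X, its half-life with Q at saturation: 4.50 d. Over the time left, X keeps 0.751 of itself, so our y is 24.7%. Balancing transfer against that loss puts Q at about 99.1% of saturation.

**The forecast.** It gives y = 28% and saturation 98.9%, holding that “Q returns nearly to saturation and slowly consumes roughly a fifth of X”. Our y is lower.

**Fading on.** The flask gives y = 25.3% and Q at 99.0%, so the forecast stands within its margin. This flask ends with 66.6% of its Z paired off and 8.13% as Q.X. Starting from the 31.8% read at 0.500 d, the fading half-life gives 25.2% at 2.0 d. The same flask read at 8.0 d has 6.00 d more to fade, so we reckon 10.0%. That flask shows 10.1%, with Q.X at 23.3%.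

Its constants are made up; what happens was integrated by code.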